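(Readings and results are simulated on assumed constants, and the scatter is random.)

Late in a run I asked what each G lost still bought as Z, and I judged the flask below in that way.

| flask | G | Q | remark | time |
|---|---|---|---|---|
| east | 0.50 M | 3 equiv | run made earlier |  |
| north-west | 1 M | 1.5 equiv | run made earlier |  |
| flask | 1.0 M | 3.00 equiv |  | 20 min |

| run | time / min | Z / % | J / % | G / % |
|---|---|---|---|---|
| east | 1.50 | 10.4 | 0.7 | 90.0 |
| east | 2.50 | 14.0 | 0.3 | 85.7 |
| east | 4.00 | 19.6 | 0.7 | 79.4 |
| east | 6.00 | 25.2 | 2.1 | 72.1 |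
| east | 8.00 | 30.6 | 2.0 | 65.6 |
| east | 12.0 | 37.9 | 4.1 | 55.2 |
| east | 20.0 | 47.4 | 6.4 | 39.4 |
| north-west | 1.50 | 9.8 | 0.2 | 90.3 |
| north-west | 3.00 | 15.1 | 0.2 | 83.9 |
| north-west | 6.00 | 24.5 | 1.3 | 73.8 |
| north-west | 10.0 | 32.8 | 2.3 | 63.2 |
| north-west | 20.0 | 44.8 | 6.1 | 45.2 |

(scatter of a reading: 0.3 percentage points)

- what was read earlier has a scatter of 0.3 percentage points, one standard deviation
- what may be going on: G + Q -> Z; Q + Z -> J; Q <-> D; Q + J -> L

- equivalents of Q to G, everything else as given, that leave most Z at 20 min
- the amount of Z then, in percent of the G charged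
- the amount of Z with the amounts as given

The east run lost G at a fractional rate of 0.0702 min⁻¹ at the start and 0.0421 min⁻¹ between 12.0 min and 20.0 min, slower by a factor of 1.67. Between 2.50 min and 6.00 min it already stood at 0.0494 min⁻¹, a factor of 1.42, which I read as Q parked reversibly as D. The further 1.17 I read as Q consumed. Q enters G + Q -> Z and Q + Z -> J alike, so I took both slowings to cancel in the yield of Z per G lost.

G is the limiting reagent, and its balance says that whatever is neither G nor Z has passed through Z. Between 10.0 min and 20.0 min in the north-west run, G fell by 18 percentage points while Z rose by 12 points. Weighted by mean G over mean Z, that shortfall gave 0.466: the fractional loss rate of Z over that of G, the selectivity factor. With g the fraction of G left, Z = (g^s − g)/(1 − s). By this rule Z peaks at 51.4%, where the exposure, the logarithm of G charged over G left, is 1.43.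

The flask has the east run's equivalents at twice its concentrations, so I ran the east clock at that speed. Exposure reached 0.931 by 10.0 min, then grew at 0.0720 min⁻¹, the Q factor applied once more, ending at 1.65. That lies past the peak, with 19.2% of G left and Z at 50.9%. Scaling Q by the two exposures put the best charge near 2.60 equivalents.

The forecast gave 50.6% at the given charge, “just past the peak”, and 51.3% at 2.6 equiv.

The flask gave 50.5%, and 51.0% at 2.64 equiv.

    G + Q → Z (k = 0.00160 M⁻¹ s⁻¹)
    Q + Z → J (k = 7.60 × 10⁻⁴ M⁻¹ s⁻¹)
    Q ⇌ D (K = 1.70, k = 0.0350 s⁻¹)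
    Q + J → L (k = 0.00360 M⁻¹ s⁻¹)

Striking out Q + J -> L made no difference worth naming to Z. At 20.0 min the flask held 19.8% of its G, and s turns that into 51.0% of Z. The same flask with 1.20 equiv of Q kept 53.2% of its G at 20.0 min, for which s gives 39.9%, and it held 39.8%.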